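**Plan**

- Cuts, in retrosynthetic order: the seven O–benzyl bonds; the six aryl C–O bonds of rings A and A' (C1–OMe, C3–O and C5–O on each ring, back to C–F); the two C4 ketones (back to carbinols) and the C6–CH2–C6' bridge (back to a carbinol formed from a ring A aldehyde and a ring A' aryllithium); the two ring A/ring B carbinol C–C bonds.
- Enabling feature: on rings A and A' the three oxygens sit at C1 (para to the C4 ketone, OMe) and at C3 and C5 (ortho to it, OH). Every one of these C–O bonds can therefore come from a C–F bond by ketone-activated substitution, methoxide para and benzyloxide ortho.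
- Forward: no ring is built. Ring B joins ring A and ring B' joins ring A' by addition of a 2,4,6-trifluorophenyl organometallic (lithium for half A, magnesium for half A') to the two protected orsellinaldehydes. The halves are joined A–CH(O)–A' through a formyl group, the bridge is deoxygenated and the outer carbinols are oxidised. The hexafluoride is then substituted six times and debenzylated.
- Stereochemistry: the target has no stereocentre. The carbinol centres made on the way are carried as racemates or diastereomer mixtures and are all removed by deoxygenation (step 8) and oxidation (step 10).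

Key step: step 11

Remark on the chemistry: "half A" is ring A with ring B (2,4-dioxygenated 6-methylphenyl), and "half A'" is ring A' with ring B' (2-methoxy-4-oxygenated 6-methylphenyl). On rings A and A', C1 carries OMe, C2 H, C3 OH, C4 the ketone, C5 OH and C6 the bridging CH2. Both ring B aldehydes are made from 2,4-dihydroxy-6-methylbenzaldehyde, because formylation of a 3-benzyloxy-5-methoxytoluene would not distinguish the two oxygens.

Remark on the chemistry: the 2,4,6-trifluorophenyl nucleophile is generated in two established ways, by deprotonation of 1,3,5-trifluorobenzene for half A and by bromine–magnesium exchange of commercial 1-bromo-2,4,6-trifluorobenzene for half A'. The two methods are interchangeable, so each half has a ready alternative if one mode of generation proves troublesome with its aldehyde.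

Step 1
Reactants: 1 2,4-dihydroxy-6-methylbenzaldehyde
Product: 2 2,4-bis(benzyloxy)-6-methylbenzaldehyde
Conditions: BnBr (2.4 equiv), K2CO3, DMF, 60 °C
Reagents that add atoms: benzyl bromide, BrCc1ccccc1
Why: Williamson etherification with excess halide and carbonate in a dipolar solvent should alkylate both phenols, including the hydrogen-bonded 2-hydroxyl, and leave the aldehyde untouched.

Step 2
Reactants: 1 2,4-dihydroxy-6-methylbenzaldehyde
Product: 3 4-(benzyloxy)-2-hydroxy-6-methylbenzaldehyde
Conditions: BnBr (1.05 equiv), NaHCO3, MeCN, 70 °C
Reagents that add atoms: benzyl bromide, BrCc1ccccc1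
Why: Regioselective Williamson etherification, since the 2-hydroxyl is locked in a hydrogen bond to the aldehyde and under a weak base only the more acidic, free 4-hydroxyl should be alkylated.

Step 3
Reactants: 3 4-(benzyloxy)-2-hydroxy-6-methylbenzaldehyde
Product: 4 4-(benzyloxy)-2-methoxy-6-methylbenzaldehyde
Conditions: MeI, K2CO3, DMF, 40 °C
Reagents that add atoms: iodomethane, CI
Why: Williamson methylation of the remaining chelated phenol, which carbonate in DMF deprotonates fully, fixes the ring B' pattern (2-OMe, 4-OBn) without ambiguity.

Step 4
Reactants: 5 1,3,5-trifluorobenzene; 2 2,4-bis(benzyloxy)-6-methylbenzaldehyde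
Product: 8 triethylsilyl ether of [2,4-bis(benzyloxy)-6-methylphenyl](2,4,6-trifluorophenyl)methanol (half A, racemic), via 2,4,6-trifluorophenyllithium 6 (not isolated), via lithium carbinolate of half A 7 (not isolated)
Conditions: 5, n-BuLi, THF, −78 °C; then 2, −78 °C; then Et3SiCl, DMAP (cat.), −78 °C → rt
Reagents that add atoms: chlorotriethylsilane, CC[Si](Cl)(CC)CC
Why: Deprotonation between two fluorines gives an aryllithium that is stable at −78 °C and adds 1,2 to the aldehyde, and the lithium alkoxide is O-silylated in the same flask (carbonyl addition followed by silyl ether formation); the new carbinol centre is racemic and is oxidised away in step 10.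

Step 5
Reactants: 9 1-bromo-2,4,6-trifluorobenzene; 4 4-(benzyloxy)-2-methoxy-6-methylbenzaldehyde
Product: 12 triethylsilyl ether of [4-(benzyloxy)-2-methoxy-6-methylphenyl](2,4,6-trifluorophenyl)methanol (half A', racemic), via 2,4,6-trifluorophenylmagnesium chloride 10 (not isolated), via chloromagnesium carbinolate of half A' 11 (not isolated)
Conditions: 9, i-PrMgCl·LiCl, THF, −15 °C; then 4, −15 → 0 °C; then imidazole, Et3SiCl, DMAP (cat.), DMF, 0 °C → rt
Reagents that add atoms: chlorotriethylsilane, CC[Si](Cl)(CC)CC
Why: Bromine–magnesium exchange on the electron-poor aryl bromide gives an arylmagnesium chloride that does not lose metal fluoride at −15 °C and adds 1,2 to the aldehyde (Grignard addition), and the magnesium alkoxide is silylated in the same flask under imidazole promotion; the racemic carbinol centre is removed in step 10.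

Step 6
Reactants: 8 half A silyl ether
Product: 15 3-{[2,4-bis(benzyloxy)-6-methylphenyl][(triethylsilyl)oxy]methyl}-2,4,6-trifluorobenzaldehyde, via ring A aryllithium 13 (not isolated), via lithium hemiaminal alkoxide 14 (not isolated)
Conditions: n-BuLi, THF, −78 °C; then DMF, −78 → −40 °C; H2O
Reagents that add atoms: N,N-dimethylformamide, CN(C)C=O
Why: The two remaining hydrogens of the trifluorophenyl ring are equivalent and each lies between two fluorines, so ortho-lithiation at −78 °C is site-unambiguous, and formylation of the aryllithium with DMF (Bouveault-type) releases the aldehyde when the hemiaminal alkoxide is hydrolysed.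

Step 7
Reactants: 12 half A' silyl ether; 15 ring A aldehyde
Product: 19 O-[bis(aryl)methyl] S-methyl dithiocarbonate (xanthate of the central carbinol, diastereomer mixture), via ring A' aryllithium 16 (not isolated), via lithium alkoxide of the central carbinol 17 (not isolated), via lithium xanthate 18 (not isolated)
Conditions: 12, n-BuLi, THF, −78 °C; then 15, −78 °C; then CS2, −78 → 0 °C; then MeI, 0 °C → rt
Reagents that add atoms: carbon disulfide, S=C=S; iodomethane, CI
Why: Ortho-lithiation between two fluorines, 1,2-addition to the aldehyde and xanthate formation from the resulting alkoxide with CS2 and MeI should run in one flask, because only the central oxygen is unprotected and an alkyllithium base leaves no amine to consume CS2; the new centre is uncontrolled and is removed in step 8.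

Step 8
Reactants: 19 central xanthate
Product: 20 bis(triethylsilyl) ether of the hexafluoro diarylmethane diol (diastereomer mixture)
Conditions: Bu3SnH, AIBN (cat.), toluene, 90 °C
Reagents that add atoms: none
Why: Barton–McCombie deoxygenation, in which the stannyl radical adds to the thiocarbonyl, the doubly benzylic C–O bond fragments to a stabilised diarylmethyl radical and this abstracts hydrogen from the stannane; aryl fluorides, benzyl ethers and silyl ethers are inert, and no β-hydrogen is available for thermal elimination.

Step 9
Reactants: 20 bis-silyl ether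
Product: 21 hexafluoro diarylmethane diol (both ring A/ring B carbinols free, diastereomer mixture)
Conditions: Bu4NF, AcOH, THF, 0 °C → rt
Reagents that add atoms: none
Why: Fluoride-mediated desilylation, buffered with acetic acid, should free both carbinols without the acid that would ionise these electron-rich benzhydrols.

Step 10
Reactants: 21 diol
Product: 22 hexafluoro bis-benzophenone (fluorine at C1, C3 and C5 of rings A and A')
Conditions: Dess–Martin periodinane, pyridine, CH2Cl2, 0 °C → rt
Reagents that add atoms: none
Why: Dess–Martin oxidation should convert both hindered secondary benzhydrols into diaryl ketones under neutral conditions that spare the diarylmethane CH2 and the benzyl ethers, and it removes the last stereocentres.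

Step 11
Reactants: 22 hexafluoro bis-benzophenone
Product: 24 heptabenzyl ether of the target (OMe at C1 and C1', OBn at C3, C5, C3', C5'), via dimethoxy tetrafluoride 23 (not isolated)
Conditions: NaOMe (2.0 equiv), DMSO, 20 °C, argon; then NaOBn (5 equiv, from BnOH and NaH in THF), 20 → 70 °C
Reagents that add atoms: sodium methoxide, [Na+].[O-]C; sodium benzyloxide, [Na+].[O-]Cc1ccccc1 (made from benzyl alcohol, OCc1ccccc1, and NaH)
Why: Each of the six substitutions is an addition–elimination in which the alkoxide adds to a fluorine-bearing carbon, the charge of the Meisenheimer anion is delocalised onto the C4 carbonyl oxygen and fluoride leaves. The closest known reaction type is alkoxide SNAr on fluorinated aryl ketones carrying fluorine ortho and para to the carbonyl; no ring closes and no stereocentre is formed. The step needs methoxide to enter only at the para carbons C1 and C1' before benzyloxide takes C3, C5, C3' and C5'. This is expected because DMSO gives a solvent-separated alkoxide with no sodium–carbonyl chelate to deliver it ortho, the para carbon is the more strongly activated and is not flanked by the twisted aroyl group, and the consumption of exactly two equivalents of methoxide is to be confirmed by 19F NMR before benzyloxide is added. The methoxy group at C1 is meta to C3 and C5 and so places no electron density on the carbons that carry charge in the later Meisenheimer anions, which keeps the ortho fluorines reactive on warming. The small fluorines keep the carbonyl conjugated with ring A, the tetra-ortho-substituted ketones resist alkoxide addition, and the benzyl ethers on rings B and B' leave no phenoxide that could close a xanthone onto an ortho C–F.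

Step 12
Reactants: 24 heptabenzyl ether
Product: 25 CNP0596095.0 (target)
Conditions: H2 (1 atm), 10% Pd/C, EtOAc–MeOH, rt
Reagents that add atoms: none
Why: Catalytic hydrogenolysis should cleave all seven benzyl aryl ethers, while the di-ortho-substituted, hydrogen-bonded benzophenone carbonyls, the aryl methyl ethers and the diarylmethane bridge are expected to persist at ambient pressure.

**Compound list**

1 | 2,4-dihydroxy-6-methylbenzaldehyde | Cc1cc(O)cc(O)c1C=O | starting material
2 | 2,4-bis(benzyloxy)-6-methylbenzaldehyde | Cc1cc(OCc2ccccc2)cc(OCc2ccccc2)c1C=O | intermediate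
3 | 4-(benzyloxy)-2-hydroxy-6-methylbenzaldehyde | Cc1cc(OCc2ccccc2)cc(O)c1C=O | intermediate
4 | 4-(benzyloxy)-2-methoxy-6-methylbenzaldehyde | COc1cc(OCc2ccccc2)cc(C)c1C=O | intermediate
5 | 1,3,5-trifluorobenzene | Fc1cc(F)cc(F)c1 | starting material
6 | 2,4,6-trifluorophenyllithium | [Li]c1c(F)cc(F)cc1F | intermediate
7 | lithium [2,4-bis(benzyloxy)-6-methylphenyl](2,4,6-trifluorophenyl)methanolate (racemic) | [Li]OC(c1c(C)cc(OCc2ccccc2)cc1OCc1ccccc1)c1c(F)cc(F)cc1F | intermediate
8 | {[2,4-bis(benzyloxy)-6-methylphenyl](2,4,6-trifluorophenyl)methoxy}triethylsilane (half A, racemic) | CC[Si](CC)(CC)OC(c1c(C)cc(OCc2ccccc2)cc1OCc1ccccc1)c1c(F)cc(F)cc1F | intermediate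
9 | 1-bromo-2,4,6-trifluorobenzene | Fc1cc(F)c(Br)c(F)c1 | starting material
10 | 2,4,6-trifluorophenylmagnesium chloride (formed as its LiCl complex) | Cl[Mg]c1c(F)cc(F)cc1F | intermediate
11 | chloromagnesium [4-(benzyloxy)-2-methoxy-6-methylphenyl](2,4,6-trifluorophenyl)methanolate (racemic) | Cl[Mg]OC(c1c(C)cc(OCc2ccccc2)cc1OC)c1c(F)cc(F)cc1F | intermediate
12 | {[4-(benzyloxy)-2-methoxy-6-methylphenyl](2,4,6-trifluorophenyl)methoxy}triethylsilane (half A', racemic) | CC[Si](CC)(CC)OC(c1c(C)cc(OCc2ccccc2)cc1OC)c1c(F)cc(F)cc1F | intermediate
13 | 3-lithio derivative of 8 (lithium between two fluorines on ring A) | CC[Si](CC)(CC)OC(c1c(C)cc(OCc2ccccc2)cc1OCc1ccccc1)c1c(F)cc(F)c([Li])c1F | intermediate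
14 | lithium hemiaminal alkoxide from 13 and DMF (ArCH(OLi)NMe2) | CC[Si](CC)(CC)OC(c1c(C)cc(OCc2ccccc2)cc1OCc1ccccc1)c1c(F)cc(F)c(C(O[Li])N(C)C)c1F | intermediate
15 | 3-{[2,4-bis(benzyloxy)-6-methylphenyl][(triethylsilyl)oxy]methyl}-2,4,6-trifluorobenzaldehyde (racemic) | CC[Si](CC)(CC)OC(c1c(C)cc(OCc2ccccc2)cc1OCc1ccccc1)c1c(F)cc(F)c(C=O)c1F | intermediate
16 | 3-lithio derivative of 12 (lithium between two fluorines on ring A') | CC[Si](CC)(CC)OC(c1c(C)cc(OCc2ccccc2)cc1OC)c1c(F)cc(F)c([Li])c1F | intermediate
17 | lithium alkoxide of the central carbinol joining rings A and A' (both outer carbinols as triethylsilyl ethers, diastereomer mixture) | CC[Si](CC)(CC)OC(c1c(C)cc(OCc2ccccc2)cc1OCc1ccccc1)c1c(F)cc(F)c(C(O[Li])c2c(F)cc(F)c(C(O[Si](CC)(CC)CC)c3c(C)cc(OCc4ccccc4)cc3OC)c2F)c1F | intermediate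
18 | lithium O-[bis(aryl)methyl] dithiocarbonate of the central carbinol (diastereomer mixture) | CC[Si](CC)(CC)OC(c1c(C)cc(OCc2ccccc2)cc1OCc1ccccc1)c1c(F)cc(F)c(C(OC(=S)S[Li])c2c(F)cc(F)c(C(O[Si](CC)(CC)CC)c3c(C)cc(OCc4ccccc4)cc3OC)c2F)c1F | intermediate
19 | O-[bis(aryl)methyl] S-methyl dithiocarbonate of the central carbinol (diastereomer mixture) | CC[Si](CC)(CC)OC(c1c(C)cc(OCc2ccccc2)cc1OCc1ccccc1)c1c(F)cc(F)c(C(OC(=S)SC)c2c(F)cc(F)c(C(O[Si](CC)(CC)CC)c3c(C)cc(OCc4ccccc4)cc3OC)c2F)c1F | intermediate
20 | bis(triethylsilyl) ether of the hexafluoro diarylmethane diol (CH2 bridge between C6 and C6', diastereomer mixture) | CC[Si](CC)(CC)OC(c1c(C)cc(OCc2ccccc2)cc1OCc1ccccc1)c1c(F)cc(F)c(Cc2c(F)cc(F)c(C(O[Si](CC)(CC)CC)c3c(C)cc(OCc4ccccc4)cc3OC)c2F)c1F | intermediate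
21 | hexafluoro diarylmethane diol (both outer carbinols free, diastereomer mixture) | OC(c1c(C)cc(OCc2ccccc2)cc1OCc1ccccc1)c1c(F)cc(F)c(Cc2c(F)cc(F)c(C(O)c3c(C)cc(OCc4ccccc4)cc3OC)c2F)c1F | intermediate
22 | hexafluoro bis-benzophenone (fluorine at C1, C3, C5 of rings A and A'; ring B 2,4-bis-OBn; ring B' 2-OMe, 4-OBn) | O=C(c1c(C)cc(OCc2ccccc2)cc1OCc1ccccc1)c1c(F)cc(F)c(Cc2c(F)cc(F)c(C(=O)c3c(C)cc(OCc4ccccc4)cc3OC)c2F)c1F | intermediate
23 | dimethoxy tetrafluoro bis-benzophenone (OMe at C1 and C1', fluorine at C3, C5, C3', C5') | O=C(c1c(C)cc(OCc2ccccc2)cc1OCc1ccccc1)c1c(F)cc(OC)c(Cc2c(OC)cc(F)c(C(=O)c3c(C)cc(OCc4ccccc4)cc3OC)c2F)c1F | intermediate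
24 | heptabenzyl ether of the target | O=C(c1c(C)cc(OCc2ccccc2)cc1OCc1ccccc1)c1c(OCc2ccccc2)cc(OC)c(Cc2c(OC)cc(OCc3ccccc3)c(C(=O)c3c(C)cc(OCc4ccccc4)cc3OC)c2OCc2ccccc2)c1OCc1ccccc1 | intermediate
25 | CNP0596095.0 | COc1cc(O)c(C(=O)c2c(C)cc(O)cc2O)c(O)c1Cc1c(OC)cc(O)c(C(=O)c2c(C)cc(O)cc2OC)c1O | target

**Summary**

Total step count: 12. Longest linear sequence: 9 steps from 2,4-dihydroxy-6-methylbenzaldehyde (steps 2, 3, 5, 7, 8, 9, 10, 11, 12; the branch through steps 1, 4, 6 is equally long).

**Steps most likely to fail**

Step 11. Methoxide may fail to discriminate para from ortho carbons, which would place methyl ethers at C3 or C5 that no later step removes. The sixth displacement at the crowded C5 fluorines may stall. Reversible deprotonation of the bridging CH2 may also slow both rings. The fallback reverses the order and relies on metal chelation instead of solvent-separated ions. It sets out from 22, which is treated with lithium benzyloxide (BnOH, LiN(SiMe3)2) in toluene, where lithium bound to the carbonyl oxygen delivers the alkoxide to the four ortho carbons only. The resulting tetra-ortho-benzyloxy para-difluoride F1 is isolated and its two remaining para fluorines are replaced with NaOMe in DMSO. This comes back to the route at 24.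

Step 7. The ortho-fluoroaryllithium may lose LiF to an aryne on warming, the crowded lithium alkoxide may be captured only partly by CS2, and proton transfer may return 12. The fallback joins the halves by a benzylic cross-coupling instead of a carbonyl addition and so also avoids the radical deoxygenation. It sets out from 15, which is reduced with NaBH4 to the benzylic alcohol F2 and converted with CBr4/PPh3 (Appel reaction) into the benzylic bromide F3. In parallel, 12 is lithiated as in step 7 to 16 and transmetalated with ZnCl2 to the arylzinc chloride F4, which does not eliminate metal fluoride. Negishi coupling of F4 with F3 under Pd(PPh3)4 (zerovalent palladium) gives the diarylmethane directly, and the fallback comes back to the route at 20.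

Step 12. The diaryl ketone carbonyls may be over-reduced to carbinol or methylene, or hydrogenolysis may stall at partly benzylated stages on the crowded ortho ethers. The fallback replaces reduction by Lewis-acid cleavage. It sets out from 24, which is treated with BCl3 and pentamethylbenzene in CH2Cl2 at −78 °C. Benzyl cations are trapped by the scavenger before they can alkylate the electron-rich rings, and the methyl ethers are expected to survive at this temperature. It comes back to the route at 25 and makes no new compound (entry F0).

**Further compounds**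

F1 | step 11 | tetra-ortho-benzyloxy para-difluoro bis-benzophenone (OBn at C3, C5, C3', C5'; fluorine at C1 and C1') | O=C(c1c(C)cc(OCc2ccccc2)cc1OCc1ccccc1)c1c(OCc2ccccc2)cc(F)c(Cc2c(F)cc(OCc3ccccc3)c(C(=O)c3c(C)cc(OCc4ccccc4)cc3OC)c2OCc2ccccc2)c1OCc1ccccc1
F2 | step 7 | (3-{[2,4-bis(benzyloxy)-6-methylphenyl][(triethylsilyl)oxy]methyl}-2,4,6-trifluorophenyl)methanol | CC[Si](CC)(CC)OC(c1c(C)cc(OCc2ccccc2)cc1OCc1ccccc1)c1c(F)cc(F)c(CO)c1F
F3 | step 7 | benzylic bromide of F2 (CH2Br in place of CH2OH) | CC[Si](CC)(CC)OC(c1c(C)cc(OCc2ccccc2)cc1OCc1ccccc1)c1c(F)cc(F)c(CBr)c1F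
F4 | step 7 | arylzinc chloride from 16 (ZnCl between two fluorines on ring A') | CC[Si](CC)(CC)OC(c1c(C)cc(OCc2ccccc2)cc1OC)c1c(F)cc(F)c([Zn]Cl)c1F
F0 | step 12 | none | none
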